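The route rests on reading the diene C9=C10–C1=C2, which spans the fusion of ring A and ring B (eremophilane numbering: ester at C3, methyls at C4 and C5, hydroxyl at C7, ketone at C8), as a terminal alkyne C10≡C1 on the quaternary carbon C5 flanked by two olefinic arms. A single ruthenium-catalysed ene–yne–ene metathesis cascade closes ring B through C9=C10 and then ring A through the C1=C2 double bond, turning an acyclic dienyne into the bicyclic core. The precursor already carries all four core stereocentres, set by an enantioselective Ireland–Claisen rearrangement (C4, C5), a Felkin reduction (C3) and an allylboration (C7), and the complete side-chain ester.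

Key step: step 15

Assumption: the (R,R)-configured bromoborane of step 2 is taken to give the (2R,3R)-acid 5; if the sense of induction is the opposite, the (S,S)-reagent is used and nothing else changes. Compounds 1, 2, 7, 10, 11, 19 and 27 are taken as commercial.

Step 1
Reactants: 1 (Z)-3-methylpent-2-en-4-yn-1-ol; 2 propanoyl chloride
Product: 3 (Z)-3-methylpent-2-en-4-yn-1-yl propanoate
Conditions: pyridine, DMAP (cat.), CH2Cl2, 0 °C → rt
Reagents that add atoms: none
Why: Acylation of the primary allylic alcohol by the acid chloride under nucleophilic catalysis should leave the terminal alkyne and the Z-olefin untouched.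

Step 2
Reactants: 3 (Z)-3-methylpent-2-en-4-yn-1-yl propanoate
Product: 5 (2R,3R)-3-ethynyl-2,3-dimethylpent-4-enoic acid, via boron ketene acetal 4 (not isolated)
Conditions: (R,R)-2-bromo-4,5-diphenyl-1,3-bis[3,5-bis(trifluoromethyl)phenylsulfonyl]-1,3,2-diazaborolidine (1.2 equiv), i-Pr2NEt, CH2Cl2, –78 °C; then –20 → 4 °C; aqueous work-up
Reagents that add atoms: none
Why: In this enantioselective boron-enolate Ireland–Claisen rearrangement, soft enolisation should give the Z(O)-ketene acetal 4, whose [3,3] shift through a chair with both methyl groups equatorial and the slim ethynyl group axial sets C2 and C3 of the acid (C4 and C5 of the target) together in the like sense, while the chiral controller on boron selects the enolate face and so the absolute configuration.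

Step 3
Reactants: 5 (2R,3R)-3-ethynyl-2,3-dimethylpent-4-enoic acid
Product: 6 (2R,3R)-3-ethynyl-N-methoxy-N,2,3-trimethylpent-4-enamide
Conditions: MeNHOMe·HCl, EDC·HCl, HOBt (cat.), N-methylmorpholine, CH2Cl2, 0 °C → rt
Reagents that add atoms: N,O-dimethylhydroxylamine hydrochloride CNOC.Cl
Why: Carbodiimide amide coupling to the Weinreb amide is a mild activation that should not epimerise the hindered α-stereocentre.

Step 4
Reactants: 6 (2R,3R)-3-ethynyl-N-methoxy-N,2,3-trimethylpent-4-enamide; 7 2-methylprop-1-enylmagnesium bromide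
Product: 8 (5R,6R)-6-ethynyl-2,5,6-trimethylocta-2,7-dien-4-one
Conditions: Me2C=CHMgBr (3 equiv), THF, 0 °C → rt; aq. NH4Cl
Reagents that add atoms: none
Why: In this Weinreb ketone synthesis the chelated tetrahedral adduct should prevent over-addition and α-epimerisation, the excess Grignard reagent merely deprotonating the terminal alkyne, which is restored on work-up.

Step 5
Reactants: 8 (5R,6R)-6-ethynyl-2,5,6-trimethylocta-2,7-dien-4-one
Product: 9 (4S,5R,6R)-6-ethynyl-2,5,6-trimethylocta-2,7-dien-4-ol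
Conditions: LiBH(s-Bu)3, THF, –78 °C; aq. NH4Cl
Reagents that add atoms: none
Why: Felkin–Anh controlled 1,2-reduction, in which the bulky hydride attacks anti to the quaternary carbon and past the α-hydrogen, should give the 4,5-anti alcohol (C3 of the target, 3S), conjugate reduction being blocked by the two β-methyl groups.

Step 6
Reactants: 10 acetaldehyde; 11 (Z)-but-2-ene
Product: 15 (2S,3S)-3-methylpent-4-en-2-ol, via (Z)-crotylpotassium 12 (not isolated), via (Z)-crotyldiisopinocampheylborane 13 (not isolated), via borinate ester 14 (not isolated)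
Conditions: KOt-Bu, n-BuLi, THF, –78 → –45 °C; (+)-Ipc2BOMe, –78 °C; BF3·OEt2; 10, –78 °C; NaOH, H2O2
Reagents that add atoms: none
Why: In this asymmetric crotylboration the (Z)-crotylborane adds through a closed chair transition state, the Z-geometry giving the syn relationship and the isopinocampheyl groups derived from (–)-α-pinene directing attack to the Re face of acetaldehyde, so both side-chain stereocentres (2S,3S) are set at once.

Step 7
Reactants: 15 (2S,3S)-3-methylpent-4-en-2-ol
Product: 16 tert-butyldimethyl{[(2S,3S)-3-methylpent-4-en-2-yl]oxy}silane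
Conditions: TBSCl, imidazole, DMF, rt
Reagents that add atoms: tert-butyldimethylsilyl chloride CC(C)(C)[Si](C)(C)Cl
Why: Standard silylation protects the secondary hydroxyl, which must survive ozonolysis, base, boranes and MnO2 until the last step.

Step 8
Reactants: 16 tert-butyldimethyl{[(2S,3S)-3-methylpent-4-en-2-yl]oxy}silane
Product: 18 (2R,3S)-3-[(tert-butyldimethylsilyl)oxy]-2-methylbutanal, via ozonide 17 (not isolated)
Conditions: O3, CH2Cl2, –78 °C; PPh3, –78 °C → rt
Reagents that add atoms: ozone O=[O+][O-]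
Why: Ozonolysis of the terminal olefin with reductive work-up should deliver the α-methyl aldehyde under cold, neutral conditions that do not epimerise the α-centre.

Step 9
Reactants: 18 (2R,3S)-3-[(tert-butyldimethylsilyl)oxy]-2-methylbutanal; 19 triethyl (E)-4-phosphonobut-2-enoate
Product: 20 ethyl (2E,4E,6S,7S)-7-[(tert-butyldimethylsilyl)oxy]-6-methylocta-2,4-dienoate
Conditions: LiN(SiMe3)2, THF, –78 → 0 °C
Reagents that add atoms: none
Why: The vinylogous Horner–Wadsworth–Emmons olefination with the stabilised phosphonate anion should form the new 4,5-double bond E and keep the 2E geometry of the reagent, the low temperature protecting the α-stereocentre of 18.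

Step 10
Reactants: 20 ethyl (2E,4E,6S,7S)-7-[(tert-butyldimethylsilyl)oxy]-6-methylocta-2,4-dienoate
Product: 21 (2E,4E,6S,7S)-7-[(tert-butyldimethylsilyl)oxy]-6-methylocta-2,4-dienoic acid
Conditions: LiOH·H2O, THF/MeOH/H2O, rt; aq. HCl to pH 3
Reagents that add atoms: lithium hydroxide [Li+].[OH-]
Why: Saponification of the ethyl ester should leave the silyl ether and the (E,E)-diene intact at room temperature.

Step 11
Reactants: 9 (4S,5R,6R)-6-ethynyl-2,5,6-trimethylocta-2,7-dien-4-ol; 21 (2E,4E,6S,7S)-7-[(tert-butyldimethylsilyl)oxy]-6-methylocta-2,4-dienoic acid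
Product: 23 (4S,5R,6R)-6-ethynyl-2,5,6-trimethylocta-2,7-dien-4-yl (2E,4E,6S,7S)-7-[(tert-butyldimethylsilyl)oxy]-6-methylocta-2,4-dienoate, via mixed anhydride 22 (not isolated)
Conditions: 2,4,6-trichlorobenzoyl chloride, Et3N, THF, rt; then 9, DMAP, toluene, rt → 40 °C
Reagents that add atoms: none
Why: Yamaguchi esterification through the mixed anhydride 22 should acylate the hindered secondary allylic alcohol with retention, and installing the whole side chain while this is the only hydroxyl of the core removes any need for a protecting group at C3.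

Step 12
Reactants: 23 (4S,5R,6R)-6-ethynyl-2,5,6-trimethylocta-2,7-dien-4-yl (2E,4E,6S,7S)-7-[(tert-butyldimethylsilyl)oxy]-6-methylocta-2,4-dienoate
Product: 25 (4S,5R,6R)-6-ethynyl-8-hydroxy-2,5,6-trimethyloct-2-en-4-yl (2E,4E,6S,7S)-7-[(tert-butyldimethylsilyl)oxy]-6-methylocta-2,4-dienoate, via B-alkyl-9-borabicyclononane 24 (not isolated)
Conditions: 9-BBN (1.3 equiv), THF, 0 °C → rt; NaBO3·4H2O, H2O, rt
Reagents that add atoms: sodium perborate [Na+].[Na+].O[B-]1(O)OO[B-](O)(O)OO1
Why: Anti-Markovnikov hydroboration–oxidation with 9-BBN should favour the monosubstituted vinyl group over the terminal alkyne, the trisubstituted olefin and the electron-poor dienoate, and perborate oxidises the C–B bond without hydrolysing the ester.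

Step 13
Reactants: 25 (4S,5R,6R)-6-ethynyl-8-hydroxy-2,5,6-trimethyloct-2-en-4-yl (2E,4E,6S,7S)-7-[(tert-butyldimethylsilyl)oxy]-6-methylocta-2,4-dienoate
Product: 26 (4S,5R,6R)-6-ethynyl-2,5,6-trimethyl-8-oxooct-2-en-4-yl (2E,4E,6S,7S)-7-[(tert-butyldimethylsilyl)oxy]-6-methylocta-2,4-dienoate
Conditions: Dess–Martin periodinane, NaHCO3, CH2Cl2, 0 °C → rt
Reagents that add atoms: none
Why: Buffered Dess–Martin oxidation of the primary alcohol should give an aldehyde that has no α-stereocentre to lose.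

Step 14
Reactants: 26 (4S,5R,6R)-6-ethynyl-2,5,6-trimethyl-8-oxooct-2-en-4-yl (2E,4E,6S,7S)-7-[(tert-butyldimethylsilyl)oxy]-6-methylocta-2,4-dienoate; 27 allenylboronic acid pinacol ester
Product: 30 (4S,5R,6R,8R,9S)-6-ethynyl-8,9-dihydroxy-2,5,6-trimethylundeca-2,10-dien-4-yl (2E,4E,6S,7S)-7-[(tert-butyldimethylsilyl)oxy]-6-methylocta-2,4-dienoate, via (E)-γ-borylallylborane 28 (not isolated), via boryl borinate adduct 29 (not isolated)
Conditions: (–)-Ipc2BH, 27, Et2O, –25 → 0 °C; 26, –78 °C; NaBO3·4H2O, THF/H2O, rt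
Reagents that add atoms: sodium perborate [Na+].[Na+].O[B-]1(O)OO[B-](O)(O)OO1
Why: In this γ-borylallylboration the allylborane 28 adds through a chair transition state in which the isopinocampheyl groups derived from (+)-α-pinene direct attack to the Si face and set the 8R carbinol (C7 of the target), and oxidation of the C–B bond with retention gives the anti-diol, whose C9 configuration is irrelevant because that carbon becomes the ketone.

Step 15
Reactants: 30 (4S,5R,6R,8R,9S)-6-ethynyl-8,9-dihydroxy-2,5,6-trimethylundeca-2,10-dien-4-yl (2E,4E,6S,7S)-7-[(tert-butyldimethylsilyl)oxy]-6-methylocta-2,4-dienoate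
Product: 31 (1R,2S,6S,7R,8aR)-6,7-dihydroxy-1,8a-dimethyl-1,2,6,7,8,8a-hexahydronaphthalen-2-yl (2E,4E,6S,7S)-7-[(tert-butyldimethylsilyl)oxy]-6-methylocta-2,4-dienoate
Conditions: second-generation Grubbs catalyst (H2IMes)(PCy3)Cl2Ru=CHPh (10 mol%), 1,4-benzoquinone (20 mol%), toluene (0.003 M), 80 °C, argon
Reagents that add atoms: none
Why: The benzylidene should initiate at the only monosubstituted olefin (the vinyl group next to the free allylic hydroxyl), the resulting alkylidene adds across the terminal alkyne in the exo sense to forge C9=C10 of the target and ring B, and the vinylcarbene so placed on C1 undergoes ring-closing metathesis with the isobutenyl olefin to forge C1=C2 and ring A, expelling 2-methylpropene on turnover. The closest known reaction type is the tandem ring-closing metathesis of dienynes to fused bicyclic 1,3-dienes. Ring B closes by a six-membered exo enyne ring closure and ring A by a six-membered diene ring closure on the conjugated carbene. No stereocentre is formed: C3, C4, C5 and C7 are carried through unchanged and the C8 carbinol is oxidised in the next step. The step needs site selectivity of initiation, because a start on the other arm would give a five-membered enyne closure and a hydroazulene skeleton; the trisubstituted, doubly branched isobutenyl cap should not initiate, high dilution without ethene suppresses intermolecular and alkyne-first pathways, and the electron-poor, internally disubstituted dienoate should stay a spectator.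

Step 16
Reactants: 31 (1R,2S,6S,7R,8aR)-6,7-dihydroxy-1,8a-dimethyl-1,2,6,7,8,8a-hexahydronaphthalen-2-yl (2E,4E,6S,7S)-7-[(tert-butyldimethylsilyl)oxy]-6-methylocta-2,4-dienoate
Product: 32 (1R,2S,7R,8aR)-7-hydroxy-1,8a-dimethyl-6-oxo-1,2,6,7,8,8a-hexahydronaphthalen-2-yl (2E,4E,6S,7S)-7-[(tert-butyldimethylsilyl)oxy]-6-methylocta-2,4-dienoate
Conditions: MnO2 (activated, excess), CH2Cl2, rt
Reagents that add atoms: none
Why: MnO2 should oxidise only the allylic (dienylic) hydroxyl to the conjugated dienone, the saturated secondary hydroxyl at C7 and the silyl ether being inert.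

Step 17
Reactants: 32 (1R,2S,7R,8aR)-7-hydroxy-1,8a-dimethyl-6-oxo-1,2,6,7,8,8a-hexahydronaphthalen-2-yl (2E,4E,6S,7S)-7-[(tert-butyldimethylsilyl)oxy]-6-methylocta-2,4-dienoate
Product: 33 (1R,2S,7R,8aR)-7-hydroxy-1,8a-dimethyl-6-oxo-1,2,6,7,8,8a-hexahydronaphthalen-2-yl (2E,4E,6S,7S)-7-hydroxy-6-methylocta-2,4-dienoate (CNP0329432.2)
Conditions: HF·pyridine, pyridine, THF, 0 °C → rt
Reagents that add atoms: none
Why: Buffered fluoride cleavage of the silyl ether should leave the α-ketol, the dienone and the allylic ester untouched.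

Compound list
1 | (Z)-3-methylpent-2-en-4-yn-1-ol | OC/C=C(/C)C#C | starting material
2 | propanoyl chloride | CCC(=O)Cl | starting material
3 | (Z)-3-methylpent-2-en-4-yn-1-yl propanoate | CCC(=O)OC/C=C(/C)C#C | intermediate
4 | Z(O)-boron ketene acetal of 3 carrying the (4R,5R)-4,5-diphenyl-1,3-bis[3,5-bis(trifluoromethyl)phenylsulfonyl]-1,3,2-diazaborolidin-2-yl group | C/C=C(\OB1N(S(=O)(=O)c2cc(cc(c2)C(F)(F)F)C(F)(F)F)[C@H](c2ccccc2)[C@@H](c2ccccc2)N1S(=O)(=O)c1cc(cc(c1)C(F)(F)F)C(F)(F)F)OC/C=C(/C)C#C | intermediate (not isolated)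
5 | (2R,3R)-3-ethynyl-2,3-dimethylpent-4-enoic acid | OC(=O)[C@H](C)[C@](C)(C#C)C=C | intermediate
6 | (2R,3R)-3-ethynyl-N-methoxy-N,2,3-trimethylpent-4-enamide | CON(C)C(=O)[C@H](C)[C@](C)(C#C)C=C | intermediate
7 | 2-methylprop-1-enylmagnesium bromide | CC(C)=C[Mg]Br | starting material
8 | (5R,6R)-6-ethynyl-2,5,6-trimethylocta-2,7-dien-4-one | CC(C)=CC(=O)[C@H](C)[C@](C)(C#C)C=C | intermediate
9 | (4S,5R,6R)-6-ethynyl-2,5,6-trimethylocta-2,7-dien-4-ol | CC(C)=C[C@H](O)[C@H](C)[C@](C)(C#C)C=C | intermediate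
10 | acetaldehyde | CC=O | starting material
11 | (Z)-but-2-ene | C/C=C\C | starting material
12 | (Z)-but-2-en-1-ylpotassium | C/C=C\C[K] | intermediate (not isolated)
13 | (Z)-but-2-en-1-yl-diisopinocampheylborane, (–)-α-pinene series | C/C=C\CB([C@H]1C[C@H]2C[C@@H]([C@@H]1C)C2(C)C)[C@H]1C[C@H]2C[C@@H]([C@@H]1C)C2(C)C | intermediate (not isolated)
14 | diisopinocampheylborinate of 15 | C[C@H](OB([C@H]1C[C@H]2C[C@@H]([C@@H]1C)C2(C)C)[C@H]1C[C@H]2C[C@@H]([C@@H]1C)C2(C)C)[C@@H](C)C=C | intermediate (not isolated)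
15 | (2S,3S)-3-methylpent-4-en-2-ol | C[C@H](O)[C@@H](C)C=C | intermediate
16 | tert-butyldimethyl{[(2S,3S)-3-methylpent-4-en-2-yl]oxy}silane | C[C@H](O[Si](C)(C)C(C)(C)C)[C@@H](C)C=C | intermediate
17 | 3-[(2R,3S)-3-(tert-butyldimethylsilyloxy)butan-2-yl]-1,2,4-trioxolane | C[C@H](O[Si](C)(C)C(C)(C)C)[C@@H](C)C1OCOO1 | intermediate (not isolated)
18 | (2R,3S)-3-[(tert-butyldimethylsilyl)oxy]-2-methylbutanal | C[C@H](O[Si](C)(C)C(C)(C)C)[C@@H](C)C=O | intermediate
19 | triethyl (E)-4-phosphonobut-2-enoate | CCOC(=O)/C=C/CP(=O)(OCC)OCC | starting material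
20 | ethyl (2E,4E,6S,7S)-7-[(tert-butyldimethylsilyl)oxy]-6-methylocta-2,4-dienoate | C[C@H](O[Si](C)(C)C(C)(C)C)[C@@H](C)/C=C/C=C/C(=O)OCC | intermediate
21 | (2E,4E,6S,7S)-7-[(tert-butyldimethylsilyl)oxy]-6-methylocta-2,4-dienoic acid | C[C@H](O[Si](C)(C)C(C)(C)C)[C@@H](C)/C=C/C=C/C(=O)O | intermediate
22 | mixed anhydride of 21 with 2,4,6-trichlorobenzoic acid | C[C@H](O[Si](C)(C)C(C)(C)C)[C@@H](C)/C=C/C=C/C(=O)OC(=O)c1c(Cl)cc(Cl)cc1Cl | intermediate (not isolated)
23 | (4S,5R,6R)-6-ethynyl-2,5,6-trimethylocta-2,7-dien-4-yl (2E,4E,6S,7S)-7-[(tert-butyldimethylsilyl)oxy]-6-methylocta-2,4-dienoate | C[C@H](O[Si](C)(C)C(C)(C)C)[C@@H](C)/C=C/C=C/C(=O)O[C@@H](C=C(C)C)[C@H](C)[C@](C)(C#C)C=C | intermediate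
24 | B-alkyl-9-borabicyclo[3.3.1]nonane from 23 | C[C@H](O[Si](C)(C)C(C)(C)C)[C@@H](C)/C=C/C=C/C(=O)O[C@@H](C=C(C)C)[C@H](C)[C@](C)(C#C)CCB1C2CCCC1CCC2 | intermediate (not isolated)
25 | (4S,5R,6R)-6-ethynyl-8-hydroxy-2,5,6-trimethyloct-2-en-4-yl (2E,4E,6S,7S)-7-[(tert-butyldimethylsilyl)oxy]-6-methylocta-2,4-dienoate | C[C@H](O[Si](C)(C)C(C)(C)C)[C@@H](C)/C=C/C=C/C(=O)O[C@@H](C=C(C)C)[C@H](C)[C@](C)(C#C)CCO | intermediate
26 | (4S,5R,6R)-6-ethynyl-2,5,6-trimethyl-8-oxooct-2-en-4-yl (2E,4E,6S,7S)-7-[(tert-butyldimethylsilyl)oxy]-6-methylocta-2,4-dienoate | C[C@H](O[Si](C)(C)C(C)(C)C)[C@@H](C)/C=C/C=C/C(=O)O[C@@H](C=C(C)C)[C@H](C)[C@](C)(C#C)CC=O | intermediate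
27 | allenylboronic acid pinacol ester | C=C=CB1OC(C)(C)C(C)(C)O1 | starting material
28 | (E)-[3-(4,4,5,5-tetramethyl-1,3,2-dioxaborolan-2-yl)allyl]diisopinocampheylborane, (+)-α-pinene series | CC1(C)OB(/C=C/CB([C@@H]2C[C@@H]3C[C@H]([C@H]2C)C3(C)C)[C@@H]2C[C@@H]3C[C@H]([C@H]2C)C3(C)C)OC1(C)C | intermediate (not isolated)
29 | 8-O-diisopinocampheylboryl 9-pinacolboryl adduct of 26 | C[C@H](O[Si](C)(C)C(C)(C)C)[C@@H](C)/C=C/C=C/C(=O)O[C@@H](C=C(C)C)[C@H](C)[C@](C)(C#C)C[C@@H](OB([C@@H]1C[C@@H]2C[C@H]([C@H]1C)C2(C)C)[C@@H]1C[C@@H]2C[C@H]([C@H]1C)C2(C)C)[C@@H](B1OC(C)(C)C(C)(C)O1)C=C | intermediate (not isolated)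
30 | (4S,5R,6R,8R,9S)-6-ethynyl-8,9-dihydroxy-2,5,6-trimethylundeca-2,10-dien-4-yl (2E,4E,6S,7S)-7-[(tert-butyldimethylsilyl)oxy]-6-methylocta-2,4-dienoate | C[C@H](O[Si](C)(C)C(C)(C)C)[C@@H](C)/C=C/C=C/C(=O)O[C@@H](C=C(C)C)[C@H](C)[C@](C)(C#C)C[C@@H](O)[C@@H](O)C=C | intermediate
31 | (1R,2S,6S,7R,8aR)-6,7-dihydroxy-1,8a-dimethyl-1,2,6,7,8,8a-hexahydronaphthalen-2-yl (2E,4E,6S,7S)-7-[(tert-butyldimethylsilyl)oxy]-6-methylocta-2,4-dienoate | C[C@H](O[Si](C)(C)C(C)(C)C)[C@@H](C)/C=C/C=C/C(=O)O[C@H]1C=CC2=C[C@H](O)[C@H](O)C[C@]2(C)[C@H]1C | intermediate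
32 | (1R,2S,7R,8aR)-7-hydroxy-1,8a-dimethyl-6-oxo-1,2,6,7,8,8a-hexahydronaphthalen-2-yl (2E,4E,6S,7S)-7-[(tert-butyldimethylsilyl)oxy]-6-methylocta-2,4-dienoate | C[C@H](O[Si](C)(C)C(C)(C)C)[C@@H](C)/C=C/C=C/C(=O)O[C@H]1C=CC2=CC(=O)[C@H](O)C[C@]2(C)[C@H]1C | intermediate
33 | (1R,2S,7R,8aR)-7-hydroxy-1,8a-dimethyl-6-oxo-1,2,6,7,8,8a-hexahydronaphthalen-2-yl (2E,4E,6S,7S)-7-hydroxy-6-methylocta-2,4-dienoate | C[C@H](O)[C@@H](C)/C=C/C=C/C(=O)O[C@H]1C=CC2=CC(=O)[C@H](O)C[C@]2(C)[C@H]1C | target

Total step count: 17. Longest linear sequence: 12 steps (steps 1–5 and 11–17; the side-chain branch, steps 6–10 followed by 11–17, is equally long).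

Steps most likely to fail

1. Step 15. The cascade may start at the wrong olefin or proceed through intermolecular enyne metathesis, giving the ring-size isomer or oligomers. The fallback consumes the alkyne first. From 30, cross enyne metathesis with ethene (1 atm, second-generation Grubbs catalyst (H2IMes)(PCy3)Cl2Ru=CHPh, CH2Cl2, 40 °C) should give the 2-substituted buta-1,3-diene, tetraene (4S,5R,6R,8R,9S)-6-(buta-1,3-dien-2-yl)-8,9-dihydroxy-2,5,6-trimethylundeca-2,10-dien-4-yl (2E,4E,6S,7S)-7-[(tert-butyldimethylsilyl)oxy]-6-methylocta-2,4-dienoate F1. After removal of ethene, the same catalyst at high dilution in toluene at 80 °C closes ring B (allylic-alcohol vinyl group onto the 1,1-disubstituted diene terminus) and ring A (diene vinyl group onto the isobutenyl group, again forming C1=C2) by two ordinary diene ring-closing metatheses, and the route is rejoined at 31.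

2. Step 2. Enolisation may give poor geometry control, the rearrangement of the hindered trisubstituted allyl unit may be slow, or the enantioselectivity may be low. The fallback separates diastereocontrol from absolute control. From 3, LiN(i-Pr)2 (2.2 equiv) and Me3SiCl in THF/DMPU at –78 °C should give the C,O-bis-silylated Z(O)-ketene acetal F2, which on warming rearranges through the same chair to the racemic C-silylated trimethylsilyl ester F3. K2CO3 in MeOH followed by acidification frees the racemic (2R*,3R*)-acid F4. Crystallisation with 1-phenylethylamine (one enantiomer, chosen by trial for the configuration of 5) should give the 1-phenylethylammonium salt F5 of the (2R,3R)-acid, and acidification returns to 5.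

3. Step 12. Hydroboration may also attack the terminal alkyne, or be incomplete at the neopentyl vinyl group. The fallback masks the alkyne. From 23, Zn(OTf)2 (cat.), Et3N and Me3SiOTf in CH2Cl2 should cap the alkyne as the alkynylsilane F6. 9-BBN and then NaBO3·4H2O give, via the B-alkylborane F7, the primary alcohol F8. AgNO3 (cat.) in aqueous acetone removes the C-silyl group without touching the silyl ether or the ester, and the route is rejoined at 25.

Further compounds
F1 | step 15 | (4S,5R,6R,8R,9S)-6-(buta-1,3-dien-2-yl)-8,9-dihydroxy-2,5,6-trimethylundeca-2,10-dien-4-yl (2E,4E,6S,7S)-7-[(tert-butyldimethylsilyl)oxy]-6-methylocta-2,4-dienoate | C[C@H](O[Si](C)(C)C(C)(C)C)[C@@H](C)/C=C/C=C/C(=O)O[C@@H](C=C(C)C)[C@H](C)[C@](C)(C(=C)C=C)C[C@@H](O)[C@@H](O)C=C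
F2 | step 2 | trimethyl{[(1Z)-1-{[(2Z)-3-methyl-5-(trimethylsilyl)pent-2-en-4-yn-1-yl]oxy}prop-1-en-1-yl]oxy}silane | C/C=C(\O[Si](C)(C)C)OC/C=C(/C)C#C[Si](C)(C)C
F3 | step 2 | racemic trimethylsilyl (2R*,3R*)-2,3-dimethyl-3-[(trimethylsilyl)ethynyl]pent-4-enoate | C[Si](C)(C)OC(=O)[C@H](C)[C@](C)(C#C[Si](C)(C)C)C=C.C[Si](C)(C)OC(=O)[C@@H](C)[C@@](C)(C#C[Si](C)(C)C)C=C
F4 | step 2 | racemic (2R*,3R*)-3-ethynyl-2,3-dimethylpent-4-enoic acid | OC(=O)[C@H](C)[C@](C)(C#C)C=C.OC(=O)[C@@H](C)[C@@](C)(C#C)C=C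
F5 | step 2 | 1-phenylethylammonium (2R,3R)-3-ethynyl-2,3-dimethylpent-4-enoate (configuration of the amine not encoded in the SMILES) | [O-]C(=O)[C@H](C)[C@](C)(C#C)C=C.CC([NH3+])c1ccccc1
F6 | step 12 | (4S,5R,6R)-2,5,6-trimethyl-6-[(trimethylsilyl)ethynyl]octa-2,7-dien-4-yl (2E,4E,6S,7S)-7-[(tert-butyldimethylsilyl)oxy]-6-methylocta-2,4-dienoate | C[C@H](O[Si](C)(C)C(C)(C)C)[C@@H](C)/C=C/C=C/C(=O)O[C@@H](C=C(C)C)[C@H](C)[C@](C)(C#C[Si](C)(C)C)C=C
F7 | step 12 | B-alkyl-9-borabicyclo[3.3.1]nonane from F6 | C[C@H](O[Si](C)(C)C(C)(C)C)[C@@H](C)/C=C/C=C/C(=O)O[C@@H](C=C(C)C)[C@H](C)[C@](C)(C#C[Si](C)(C)C)CCB1C2CCCC1CCC2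
F8 | step 12 | (4S,5R,6R)-8-hydroxy-2,5,6-trimethyl-6-[(trimethylsilyl)ethynyl]oct-2-en-4-yl (2E,4E,6S,7S)-7-[(tert-butyldimethylsilyl)oxy]-6-methylocta-2,4-dienoate | C[C@H](O[Si](C)(C)C(C)(C)C)[C@@H](C)/C=C/C=C/C(=O)O[C@@H](C=C(C)C)[C@H](C)[C@](C)(C#C[Si](C)(C)C)CCO
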